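The route rests on disconnecting, in the central dihydropyran (ring C), the bond between C3 of quinolone A and the isobutyl-bearing CH. The feature exploited is that C3 is the nucleophilic β-carbon of a 4-alkoxy-2-quinolone enol ether, while the CH, with 2-methylprop-1-enyl in place of isobutyl, is the secondary terminus of a dimethylallyl cation. The key step ionises an allylic ethyl ether and closes ring C by intramolecular Friedel–Crafts allylation, setting the third stereocentre from the two already present. Its precursor is an aryl ether: quinolone A bound through O4 to C4 of the cis-3,4-disubstituted 2,2-dimethyldihydropyran (ring D) of quinolone B, whose C3 carries the 1-ethoxy-3-methylbut-2-enyl chain.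

Key step: step 8

Remark on the chemistry: the target descriptors read from the SMILES are S (isobutyl-bearing carbon), S (ring-fusion CH next to CMe2) and R (ring-fusion O–CH); the isobutyl group and both ring-fusion hydrogens lie on one face of ring C. The ethoxy-bearing carbon of 12, 13, 16 and 17 is carried as both epimers (left undefined in the SMILES), because step 8 turns it into a planar cation.

Step 1
Reactants: 1 2,3-dimethoxyaniline
Product: 3 2,3-dimethoxy-N-methylaniline, via N-(methoxymethyl)-2,3-dimethoxyaniline 2 (not isolated)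
Conditions: (CH2O)n, NaOMe, MeOH, 65 °C; then NaBH4, 65 °C
Reagents that add atoms: paraformaldehyde (formaldehyde), C=O
Why: reductive amination in which the aniline is first converted into its N,O-hemiaminal ether and this is then reduced by borohydride, a sequence that stops cleanly at the mono-N-methyl stage.

Step 2
Reactants: 3 2,3-dimethoxy-N-methylaniline; 4 diethyl malonate
Product: 6 4-hydroxy-7,8-dimethoxy-1-methylquinolin-2(1H)-one, via ethyl 3-[(2,3-dimethoxyphenyl)(methyl)amino]-3-oxopropanoate 5 (not isolated)
Conditions: neat, 170 °C (EtOH distilled off); then Ph2O, 250 °C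
Reagents that add atoms: none
Why: malonate cyclocondensation (aminolysis, then intramolecular Friedel–Crafts-type C-acylation), which can only occur at the single free ortho position, para to a methoxy group, and so should give the 7,8-dimethoxy pattern.

Step 3
Reactants: 6 4-hydroxy-7,8-dimethoxy-1-methylquinolin-2(1H)-one; 7 3-methylbut-2-enoic acid
Product: 9 7,8-dimethoxy-2,2,6-trimethyl-2,3-dihydro-4H-pyrano[3,2-c]quinoline-4,5(6H)-dione, via 3-(3-methylbut-2-enoyl)-4-hydroxyquinolone 8 (not isolated)
Conditions: P2O5/MeSO3H (1:10 w/w), 70 °C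
Reagents that add atoms: none
Why: chromanone annulation, that is Friedel–Crafts C-acylation at the nucleophilic C3 followed by 6-endo-trig oxa-Michael addition of the 4-OH to the β,β-dimethyl enone, which builds ring D with its gem-dimethyl carbon.

Step 4
Reactants: 9 7,8-dimethoxy-2,2,6-trimethyl-2,3-dihydro-4H-pyrano[3,2-c]quinoline-4,5(6H)-dione; 10 1,1-diethoxy-3-methylbut-2-ene
Product: 12 3-(1-ethoxy-3-methylbut-2-en-1-yl)-7,8-dimethoxy-2,2,6-trimethyl-2,3-dihydro-4H-pyrano[3,2-c]quinoline-4,5(6H)-dione, via trimethylsilyl enol ether 11 (not isolated)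
Conditions: TMSOTf, i-Pr2NEt, CH2Cl2, −78 °C; then 10, −78 → −20 °C
Reagents that add atoms: none
Why: one-pot soft enolisation and Mukaiyama-type addition of the enol silane to the oxocarbenium ion of the acetal (1,2-attack) should give the β-ethoxy ketone as a racemic mixture of diastereomers, of which C3 is equilibrated in step 5 and the ethoxy carbon is erased in step 8.

Step 5
Reactants: 12 3-(1-ethoxy-3-methylbut-2-en-1-yl)-7,8-dimethoxy-2,2,6-trimethyl-2,3-dihydro-4H-pyrano[3,2-c]quinoline-4,5(6H)-dione
Product: 13 (3R,4R)-3-(1-ethoxy-3-methylbut-2-en-1-yl)-4-hydroxy-7,8-dimethoxy-2,2,6-trimethyl-2,3,4,6-tetrahydro-5H-pyrano[3,2-c]quinolin-5-one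
Conditions: RuCl[(R,R)-TsDPEN](p-cymene) (2 mol %), HCO2H/Et3N (5:2), DMF, 40 °C
Reagents that add atoms: none
Why: asymmetric transfer hydrogenation with dynamic kinetic resolution, in which C3 epimerises through the enol while the catalyst sets C4 as R (by analogy with chroman-4-one reductions) and hydride enters anti to the C3 substituent, so the 3,4-cis alcohol should result.

Step 6
Reactants: 6 4-hydroxy-7,8-dimethoxy-1-methylquinolin-2(1H)-one
Product: 15 4-chloro-7,8-dimethoxy-1-methylquinolin-2(1H)-one, via aryl phosphorodichloridate 14 (not isolated)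
Conditions: POCl3, MeCN, 80 °C
Reagents that add atoms: phosphoryl chloride (POCl3), O=P(Cl)(Cl)Cl
Why: deoxychlorination of the vinylogous acid by O-phosphorylation and addition–elimination of chloride, with the N-methyl lactam carbonyl unable to react.

Step 7
Reactants: 13 (3R,4R)-3-(1-ethoxy-3-methylbut-2-en-1-yl)-4-hydroxy-7,8-dimethoxy-2,2,6-trimethyl-2,3,4,6-tetrahydro-5H-pyrano[3,2-c]quinolin-5-one; 15 4-chloro-7,8-dimethoxy-1-methylquinolin-2(1H)-one
Product: 17 4-{[(3S,4R)-3-(1-ethoxy-3-methylbut-2-en-1-yl)-7,8-dimethoxy-2,2,6-trimethyl-5-oxo-3,4,5,6-tetrahydro-2H-pyrano[3,2-c]quinolin-4-yl]oxy}-7,8-dimethoxy-1-methylquinolin-2(1H)-one, via sodium alkoxide 16 (not isolated)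
Conditions: NaH, DMF, 0 °C; then 15, 0 → 60 °C
Reagents that add atoms: none
Why: nucleophilic aromatic substitution (addition–elimination) of the alkoxide at C4 of the 4-chloro-2-quinolone leaves the carbinol C–O bond untouched, so the cis relationship is retained (the C3 descriptor changes only through substituent priority).

Step 8
Reactants: 17 4-{[(3S,4R)-3-(1-ethoxy-3-methylbut-2-en-1-yl)-7,8-dimethoxy-2,2,6-trimethyl-5-oxo-3,4,5,6-tetrahydro-2H-pyrano[3,2-c]quinolin-4-yl]oxy}-7,8-dimethoxy-1-methylquinolin-2(1H)-one
Product: 19 the 2-methylprop-1-enyl analogue of the target (cis-fused hexacycle), via allyl cation 18 (not isolated)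
Conditions: TfOH (10 mol %), CH2Cl2/HFIP (4:1), −20 → 0 °C
Reagents that add atoms: none
Why: catalytic TfOH in HFIP ionises the allylic C–OEt bond of 17 to the alkyl-substituted 1,1-dimethylallyl cation 18, whose secondary terminus is attacked by C3 of quinolone A (the β-carbon of its 4-alkoxy enol ether), and loss of the C3 proton restores the quinolone. The closest known reaction type is the intramolecular Friedel–Crafts allylic alkylation of electron-rich arenes by allylic alcohols or ethers that is used to make chromans. Ring C closes in a 6-(enolendo)-exo-trig mode, the allyl π-system staying outside the new ring. The new stereocentre is controlled by the adjacent ring-fusion carbon C3 of ring D: in the chair-like transition state its C–H bond lies in the plane of the cation and eclipses the alkenyl carbon (least allylic strain), the arene is delivered by the O4 tether to the face syn to that oxygen, and the 2-methylprop-1-enyl group becomes pseudo-equatorial, trans to the CMe2 carbon and cis to both ring-fusion hydrogens, while the cis ring fusion is already set by steps 5 and 7. The step needs ionisation of the allylic ether in preference to the C4–O aryl ether of ring D and bond formation at the secondary and not the tertiary allyl terminus; the first is secured by the more basic and better stabilised allylic ether under catalytic acid at low temperature, the second by six- versus eight-membered ring closure.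

Step 9
Reactants: 19 the 2-methylprop-1-enyl analogue of the target
Product: 20 CNP0275598.1 (target)
Conditions: H2 (1 atm), [Ir(cod)(PCy3)(py)]PF6 (5 mol %), CH2Cl2, 23 °C
Reagents that add atoms: none
Why: homogeneous catalytic hydrogenation with a cationic iridium catalyst should saturate the hindered trisubstituted alkene to the isobutyl group without creating a stereocentre and without hydrogenolysing the C–O bonds at the ring-fusion carbon.

Compound list
1 | 2,3-dimethoxyaniline | COc1cccc(N)c1OC | starting material
2 | N-(methoxymethyl)-2,3-dimethoxyaniline (formed in situ) | COCNc1cccc(OC)c1OC | intermediate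
3 | 2,3-dimethoxy-N-methylaniline | CNc1cccc(OC)c1OC | intermediate
4 | diethyl malonate | CCOC(=O)CC(=O)OCC | starting material
5 | ethyl 3-[(2,3-dimethoxyphenyl)(methyl)amino]-3-oxopropanoate (formed in situ) | CCOC(=O)CC(=O)N(C)c1cccc(OC)c1OC | intermediate
6 | 4-hydroxy-7,8-dimethoxy-1-methylquinolin-2(1H)-one | COc1ccc2c(O)cc(=O)n(C)c2c1OC | intermediate
7 | 3-methylbut-2-enoic acid | CC(C)=CC(=O)O | starting material
8 | 4-hydroxy-7,8-dimethoxy-1-methyl-3-(3-methylbut-2-enoyl)quinolin-2(1H)-one (formed in situ) | COc1ccc2c(O)c(C(=O)C=C(C)C)c(=O)n(C)c2c1OC | intermediate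
9 | 7,8-dimethoxy-2,2,6-trimethyl-2,3-dihydro-4H-pyrano[3,2-c]quinoline-4,5(6H)-dione | COc1ccc2c(c1OC)n(C)c(=O)c1c2OC(C)(C)CC1=O | intermediate
10 | 1,1-diethoxy-3-methylbut-2-ene | CCOC(OCC)C=C(C)C | starting material
11 | 7,8-dimethoxy-2,2,6-trimethyl-4-[(trimethylsilyl)oxy]-2,6-dihydro-5H-pyrano[3,2-c]quinolin-5-one (formed in situ) | COc1ccc2c(c1OC)n(C)c(=O)c1c2OC(C)(C)C=C1O[Si](C)(C)C | intermediate
12 | 3-(1-ethoxy-3-methylbut-2-en-1-yl)-7,8-dimethoxy-2,2,6-trimethyl-2,3-dihydro-4H-pyrano[3,2-c]quinoline-4,5(6H)-dione (racemic mixture of diastereomers) | COc1ccc2c(c1OC)n(C)c(=O)c1c2OC(C)(C)C(C(OCC)C=C(C)C)C1=O | intermediate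
13 | (3R,4R)-3-(1-ethoxy-3-methylbut-2-en-1-yl)-4-hydroxy-7,8-dimethoxy-2,2,6-trimethyl-2,3,4,6-tetrahydro-5H-pyrano[3,2-c]quinolin-5-one (3,4-cis; both epimers at the ethoxy carbon) | O[C@H]1c2c(c3ccc(OC)c(OC)c3n(C)c2=O)OC(C)(C)[C@H]1C(OCC)C=C(C)C | intermediate
14 | 7,8-dimethoxy-1-methyl-2-oxo-1,2-dihydroquinolin-4-yl phosphorodichloridate (formed in situ) | COc1ccc2c(OP(=O)(Cl)Cl)cc(=O)n(C)c2c1OC | intermediate
15 | 4-chloro-7,8-dimethoxy-1-methylquinolin-2(1H)-one | COc1ccc2c(Cl)cc(=O)n(C)c2c1OC | intermediate
16 | sodium (3R,4R)-3-(1-ethoxy-3-methylbut-2-en-1-yl)-7,8-dimethoxy-2,2,6-trimethyl-5-oxo-3,4,5,6-tetrahydro-2H-pyrano[3,2-c]quinolin-4-olate (formed in situ) | [Na+].[O-][C@H]1c2c(c3ccc(OC)c(OC)c3n(C)c2=O)OC(C)(C)[C@H]1C(OCC)C=C(C)C | intermediate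
17 | 4-{[(3S,4R)-3-(1-ethoxy-3-methylbut-2-en-1-yl)-7,8-dimethoxy-2,2,6-trimethyl-5-oxo-3,4,5,6-tetrahydro-2H-pyrano[3,2-c]quinolin-4-yl]oxy}-7,8-dimethoxy-1-methylquinolin-2(1H)-one (3,4-cis) | COc1ccc2c(O[C@H]3c4c(c5ccc(OC)c(OC)c5n(C)c4=O)OC(C)(C)[C@H]3C(OCC)C=C(C)C)cc(=O)n(C)c2c1OC | intermediate
18 | allyl cation formed from 17 by loss of ethoxide (formed in situ) | COc1ccc2c(O[C@H]3c4c(c5ccc(OC)c(OC)c5n(C)c4=O)OC(C)(C)[C@H]3[CH+]C=C(C)C)cc(=O)n(C)c2c1OC | intermediate
19 | 2-methylprop-1-enyl analogue of the target (S at the alkenyl-bearing carbon; S and R at the ring-fusion carbons; alkenyl group and both ring-fusion hydrogens on one face) | COc1ccc2c3c(c(=O)n(C)c2c1OC)[C@@H](C=C(C)C)[C@H]1[C@@H](O3)c2c(c3ccc(OC)c(OC)c3n(C)c2=O)OC1(C)C | intermediate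
20 | CNP0275598.1 (cis-fused bis-pyranoquinolinone; isobutyl carbon S, ring-fusion CH next to CMe2 S, ring-fusion O–CH R) | COc1ccc2c3c(c(=O)n(C)c2c1OC)[C@@H](CC(C)C)[C@H]1[C@@H](O3)c2c(c3ccc(OC)c(OC)c3n(C)c2=O)OC1(C)C | target

Total step count: 9. Longest linear sequence: 8 steps (steps 1–5 and 7–9; step 6 is the side branch from 6).

Steps most likely to fail

Step 8. The acid may ionise the wrong C–O bond (the C4 aryl ether, with loss of quinolone A), the cation may lose the ring-fusion proton to give a diene, or the arene may add to the wrong face. The fallback builds ring C in the opposite bond order and sets out from ketone 9 and quinolone 6. Aldol condensation of 9 with 3-methylbutanal (pyrrolidine cat., EtOH, 60 °C) would give the 3-(3-methylbutylidene) enone F1. Conjugate addition of 6 through C3 under a chiral primary amine salt of the appropriate handedness (9-amino-9-deoxy-epi-quinine or 9-amino-9-deoxy-epi-quinidine, TFA), a warfarin-type Michael addition, followed by closure of the 4-OH onto the ketone, would give the cyclic hemiketal F2. In F2 the isobutyl-bearing centre is set by the catalyst and the ring-fusion CH by thermodynamic protonation. Ionic reduction (Et3SiH, BF3·OEt2, CH2Cl2, −78 °C) through the oxocarbenium ion should deliver hydride cis to the ring-fusion hydrogen and comes back to the route at target 20. In this fallback ring C is closed through its C–O bond.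

Step 5. Epimerisation at the hindered C3 may be too slow for a dynamic resolution, and the enol may expel ethoxide. The fallback sets out from 12 and uses a non-dynamic, reagent-controlled reduction: oxazaborolidine-catalysed borane reduction ((S)-2-methyl-oxazaborolidine from diphenylprolinol, BH3·SMe2, THF, −20 °C). Both ketone enantiomers are expected to be reduced from the same carbonyl face, so the (3R)-ketone gives 13 and the (3S)-ketone gives the (3S,4R)-trans alcohol F3. After chromatographic separation the fallback comes back at 13. F3 can be recycled by oxidation (MnO2, CH2Cl2) to 12 and base epimerisation (DBU).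

Step 7. Addition–elimination by the hindered secondary alkoxide may be slow, and prolonged heating with base may dehydrate the alcohol to the 2H-pyran. The fallback sets out from 6 and 13 and replaces the substitution by a cross-coupling. Quinolone 6 with Tf2O and pyridine (CH2Cl2, 0 °C) would give the 4-triflate F4. Palladium-catalysed C–O coupling of F4 with 13 (Pd2(dba)3, RockPhos, Cs2CO3, toluene, 80 °C) should form the same aryl ether with retention at the carbinol carbon and comes back at 17.

Further compounds
F1 | step 8 | 7,8-dimethoxy-2,2,6-trimethyl-3-(3-methylbutylidene)-2,3-dihydro-4H-pyrano[3,2-c]quinoline-4,5(6H)-dione | COc1ccc2c(c1OC)n(C)c(=O)c1c2OC(C)(C)C(=CCC(C)C)C1=O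
F2 | step 8 | cyclic hemiketal of the Michael adduct (the target with OH in place of H at the ring-fusion O–C carbon) | COc1ccc2c3c(c(=O)n(C)c2c1OC)[C@@H](CC(C)C)[C@H]1C(O)(O3)c2c(c3ccc(OC)c(OC)c3n(C)c2=O)OC1(C)C
F3 | step 5 | (3S,4R)-3-(1-ethoxy-3-methylbut-2-en-1-yl)-4-hydroxy-7,8-dimethoxy-2,2,6-trimethyl-2,3,4,6-tetrahydro-5H-pyrano[3,2-c]quinolin-5-one (3,4-trans) | O[C@H]1c2c(c3ccc(OC)c(OC)c3n(C)c2=O)OC(C)(C)[C@@H]1C(OCC)C=C(C)C
F4 | step 7 | 7,8-dimethoxy-1-methyl-2-oxo-1,2-dihydroquinolin-4-yl trifluoromethanesulfonate | COc1ccc2c(OS(=O)(=O)C(F)(F)F)cc(=O)n(C)c2c1OC
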